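**Plan**
- Target: achiral biflavone ether. Unit 1 is a 5-hydroxy-7-methoxyflavone whose ring B oxygen (O4') is bonded to C6 of unit 2, an apigenin.
- First cut: ring C of unit 1 at O1–C2 and C2–C3, giving a 4-formylphenyl ether of unit 2 and a 2'-hydroxyacetophenone (chalcone route).
- Second cut: ring A of unit 2 at C7–C8 and C5–C6. C6 with its ether oxygen and the neighbouring C7 are an aryloxyacetyl unit; C8 and C5 are the 2-methyl group and the 3-ester on adjacent carbons (C8a, C4a) of a 4-pyranone, which is ring C of unit 2.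
- Third cut: the pyranone at C3–C4 and O1–C6, giving methyl acetoacetate and an arylpropioloyl chloride; the diaryl ether oxygen comes from a phenoxide alkylation at a primary carbon.
- Forward order: ring C of unit 2 (as a monocyclic pyranone), then ring A of unit 2 by anionic benzannulation, then ring C of unit 1, then global debenzylation.
- Stereochemistry: the target has no stereocentre. The only stereo element on the way is the E-enone of the chalcone, set thermodynamically and consumed in the next step.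

Key step: step 5

Remark: flavone numbering is used throughout; compounds 1, 3, 7, 8 and 15 are taken as commercial.

**Route**

Step 1
Reactants: 1 1-(benzyloxy)-4-ethynylbenzene
Product: 2 3-[4-(benzyloxy)phenyl]prop-2-ynoic acid
Conditions: n-BuLi (1.05 equiv), THF, −78 °C; CO2 (gas), −78 °C to rt; 1 M HCl
Reagents that add atoms: carbon dioxide O=C=O
Why: Deprotonation of the terminal alkyne and carboxylation of the lithium acetylide is the standard route to arylpropiolic acids, and the benzyl ether is inert to n-BuLi at −78 °C.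

Step 2
Reactants: 2 3-[4-(benzyloxy)phenyl]prop-2-ynoic acid; 3 methyl acetoacetate
Product: 6 methyl 6-[4-(benzyloxy)phenyl]-2-methyl-4-oxo-4H-pyran-3-carboxylate, via arylpropioloyl chloride 4 (not isolated), via acyclic triketo ynone ester 5 (not isolated)
Conditions: (COCl)2, DMF (cat.), CH2Cl2, 0 °C to rt, evaporate; then 3, MgCl2, pyridine, CH2Cl2, 0 °C to rt; then Et3N, rt; 1 M HCl work-up
Reagents that add atoms: none
Why: Acid chloride formation and C-acylation of the magnesium chelate of the β-keto ester (Rathke conditions) should give the 2-acyl ynone, whose acetyl enol oxygen adds 6-endo-dig to the ynone (oxa-Michael) to close the 4-pyranone, the classical outcome of arylpropioloyl chlorides and acetoacetates.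

Step 3
Reactants: 7 4-hydroxybenzaldehyde; 8 2-chloro-N-methoxy-N-methylacetamide
Product: 9 2-(4-formylphenoxy)-N-methoxy-N-methylacetamide
Conditions: K2CO3, KI (cat.), DMF, 60 °C
Reagents that add atoms: none
Why: Williamson ether synthesis by SN2 displacement at the primary, carbonyl-activated chloride (iodide catalysis) puts the future C6 ether oxygen in place without any crowding.

Step 4
Reactants: 9 2-(4-formylphenoxy)-N-methoxy-N-methylacetamide
Product: 10 2-[4-(1,3-dioxolan-2-yl)phenoxy]-N-methoxy-N-methylacetamide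
Conditions: ethylene glycol, p-TsOH·H2O (cat.), toluene, reflux, Dean–Stark
Reagents that add atoms: ethylene glycol OCCO
Why: Acid-catalysed acetalisation with azeotropic removal of water masks the aldehyde against the carbanion chemistry of step 5, while the Weinreb amide and the aryl ether are unaffected.

Step 5
Reactants: 6 methyl 6-[4-(benzyloxy)phenyl]-2-methyl-4-oxo-4H-pyran-3-carboxylate; 10 2-[4-(1,3-dioxolan-2-yl)phenoxy]-N-methoxy-N-methylacetamide
Product: 12 2-[4-(benzyloxy)phenyl]-6-[4-(1,3-dioxolan-2-yl)phenoxy]-5,7-dihydroxy-4H-chromen-4-one, via open-chain aryloxymethyl ketone 11 (not isolated)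
Conditions: LiN(i-Pr)2 (1.05 equiv), THF, −78 °C; 10 (1.1 equiv), −78 to −30 °C; LiN(i-Pr)2 (2.5 equiv), −78 °C to rt; sat. aq. NH4Cl, 0 °C
Reagents that add atoms: none
Why: Proposed new method: the 2-methyl group of 6 is vinylogous to both the C4 carbonyl and the C3 ester, so LiN(i-Pr)2 should give the extended enolate, whose exocyclic carbon attacks the Weinreb amide (C7–C8) to give a chelated tetrahedral adduct; the second charge of base removes the still acidic pyranyl CH2 proton, which expels LiN(OMe)Me and leaves the enolate of ketone 11, and a further deprotonation on the aryloxy side gives a dienolate whose more basic ArO–CH carbon attacks the neighbouring ester (C5–C6) and displaces methoxide, after which double enolisation aromatises ring A. The closest known reaction type is the tandem Claisen–Dieckmann (anionic 4+2) benzannulation of lithiated ortho-toluates by esters or Weinreb amides to 1,3-dihydroxyarenes, and lateral lithiation and acylation of 2-methyl-4-pyranones is known on its own. The one ring closed, ring A of unit 2, forms by a 6-exo-trig Dieckmann acylation followed by irreversible tautomerisation to the phloroglucinol-type arene. No stereocentre is formed. Selectivity needed: carbon, not oxygen, must acylate in both events, and the ester, not the pyranone C4 carbonyl at the same distance, must be attacked; the amide is a poor O-acylating agent, the fused 2-pyranone from O-attack of the ketone enolate on the ester is reopened by the methoxide present, addition to the cross-conjugated C4 carbonyl is a reversible aldol, and only the ester pathway ends in an aromatic diphenoxide. Staging the base (one equivalent before the amide, the rest after) keeps the amide from being enolised before it is acylated, and the NH4Cl quench spares the dioxolane.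

Step 6
Reactants: 12 2-[4-(benzyloxy)phenyl]-6-[4-(1,3-dioxolan-2-yl)phenoxy]-5,7-dihydroxy-4H-chromen-4-one
Product: 14 4-({5,7-bis(benzyloxy)-2-[4-(benzyloxy)phenyl]-4-oxo-4H-chromen-6-yl}oxy)benzaldehyde, via tribenzyl ether dioxolane 13 (not isolated)
Conditions: BnBr (3 equiv), K2CO3, DMF, 70 °C; then 2 M HCl, THF, rt
Reagents that add atoms: benzyl bromide BrCc1ccccc1; water O
Why: Williamson O-benzylation in DMF with heating should etherify both the 7-hydroxyl and the chelated 5-hydroxyl (as for 5,6,7-trioxygenated flavones), and acid-catalysed acetal hydrolysis in the work-up frees the aldehyde while the benzyl ethers and the flavone tolerate dilute acid at room temperature.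

Step 7
Reactants: 15 1-(2,6-dihydroxy-4-methoxyphenyl)ethan-1-one
Product: 16 1-[2-(benzyloxy)-6-hydroxy-4-methoxyphenyl]ethan-1-one
Conditions: BnBr (1.0 equiv), K2CO3 (1.1 equiv), acetone, reflux
Reagents that add atoms: benzyl bromide BrCc1ccccc1
Why: Williamson mono-benzylation of the symmetric diphenol should stop after one ether, because the remaining hydroxyl is locked in a strong hydrogen bond to the acetyl group and only one equivalent of halide is supplied.

Step 8
Reactants: 14 4-({5,7-bis(benzyloxy)-2-[4-(benzyloxy)phenyl]-4-oxo-4H-chromen-6-yl}oxy)benzaldehyde; 16 1-[2-(benzyloxy)-6-hydroxy-4-methoxyphenyl]ethan-1-one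
Product: 17 (E)-1-[2-(benzyloxy)-6-hydroxy-4-methoxyphenyl]-3-[4-({5,7-bis(benzyloxy)-2-[4-(benzyloxy)phenyl]-4-oxo-4H-chromen-6-yl}oxy)phenyl]prop-2-en-1-one
Conditions: KOH (50% aq., excess), EtOH–THF, rt; 1 M HCl to pH 4
Reagents that add atoms: none
Why: Claisen–Schmidt aldol condensation of the methyl ketone with the non-enolisable aryl aldehyde forms the future C2–C3 bond of unit 1, and E1cB dehydration gives the thermodynamically favoured E-enone.

Step 9
Reactants: 17 the (E)-2'-hydroxychalcone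
Product: 18 5-(benzyloxy)-2-[4-({5,7-bis(benzyloxy)-2-[4-(benzyloxy)phenyl]-4-oxo-4H-chromen-6-yl}oxy)phenyl]-7-methoxy-4H-chromen-4-one
Conditions: I2 (0.1 equiv), DMSO, 130 °C; aq. Na2S2O3 work-up
Reagents that add atoms: none
Why: Iodine–dimethyl sulfoxide oxidative cyclisation of a 2'-hydroxychalcone (6-endo-trig oxa-Michael addition to the flavanone, α-iodination and loss of HI, with DMSO reoxidising HI) closes ring C of unit 1, and any flavanone already present converges on the same flavone.

Step 10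
Reactants: 18 the tetra-O-benzyl biflavone
Product: 19 neocryptomerin, 5,7-dihydroxy-6-[4-(5-hydroxy-7-methoxy-4-oxo-4H-chromen-2-yl)phenoxy]-2-(4-hydroxyphenyl)-4H-chromen-4-one
Conditions: H2 (1 atm), 10% Pd/C, THF–MeOH, rt
Reagents that add atoms: none
Why: Catalytic hydrogenolysis should cleave the four aryl benzyl ethers, while the methyl ether, the diaryl ether and the flavone C2–C3 double bonds are not reduced at atmospheric pressure and room temperature.

**Compound list**

1 | 1-(benzyloxy)-4-ethynylbenzene | C#Cc1ccc(OCc2ccccc2)cc1 | starting material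
2 | 3-[4-(benzyloxy)phenyl]prop-2-ynoic acid | OC(=O)C#Cc1ccc(OCc2ccccc2)cc1 | intermediate
3 | methyl acetoacetate | CC(=O)CC(=O)OC | starting material
4 | 3-[4-(benzyloxy)phenyl]prop-2-ynoyl chloride (not isolated) | ClC(=O)C#Cc1ccc(OCc2ccccc2)cc1 | intermediate
5 | methyl 2-acetyl-5-[4-(benzyloxy)phenyl]-3-oxopent-4-ynoate (not isolated) | COC(=O)C(C(C)=O)C(=O)C#Cc1ccc(OCc2ccccc2)cc1 | intermediate
6 | methyl 6-[4-(benzyloxy)phenyl]-2-methyl-4-oxo-4H-pyran-3-carboxylate | COC(=O)C1=C(C)OC(=CC1=O)c1ccc(OCc2ccccc2)cc1 | intermediate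
7 | 4-hydroxybenzaldehyde | O=Cc1ccc(O)cc1 | starting material
8 | 2-chloro-N-methoxy-N-methylacetamide | CON(C)C(=O)CCl | starting material
9 | 2-(4-formylphenoxy)-N-methoxy-N-methylacetamide | CON(C)C(=O)COc1ccc(C=O)cc1 | intermediate
10 | 2-[4-(1,3-dioxolan-2-yl)phenoxy]-N-methoxy-N-methylacetamide | CON(C)C(=O)COc1ccc(cc1)C1OCCO1 | intermediate
11 | methyl 6-[4-(benzyloxy)phenyl]-2-{3-[4-(1,3-dioxolan-2-yl)phenoxy]-2-oxopropyl}-4-oxo-4H-pyran-3-carboxylate (not isolated) | COC(=O)C1=C(CC(=O)COc2ccc(cc2)C2OCCO2)OC(=CC1=O)c1ccc(OCc2ccccc2)cc1 | intermediate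
12 | 2-[4-(benzyloxy)phenyl]-6-[4-(1,3-dioxolan-2-yl)phenoxy]-5,7-dihydroxy-4H-chromen-4-one | Oc1cc2oc(cc(=O)c2c(O)c1Oc3ccc(cc3)C4OCCO4)-c5ccc(OCc6ccccc6)cc5 | intermediate
13 | 5,7-bis(benzyloxy)-2-[4-(benzyloxy)phenyl]-6-[4-(1,3-dioxolan-2-yl)phenoxy]-4H-chromen-4-one (not isolated) | O=c1cc(-c2ccc(OCc3ccccc3)cc2)oc2cc(OCc3ccccc3)c(Oc3ccc(cc3)C3OCCO3)c(OCc3ccccc3)c12 | intermediate
14 | 4-({5,7-bis(benzyloxy)-2-[4-(benzyloxy)phenyl]-4-oxo-4H-chromen-6-yl}oxy)benzaldehyde | O=Cc1ccc(Oc2c(OCc3ccccc3)cc3oc(-c4ccc(OCc5ccccc5)cc4)cc(=O)c3c2OCc2ccccc2)cc1 | intermediate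
15 | 1-(2,6-dihydroxy-4-methoxyphenyl)ethan-1-one | COc1cc(O)c(C(C)=O)c(O)c1 | starting material
16 | 1-[2-(benzyloxy)-6-hydroxy-4-methoxyphenyl]ethan-1-one | COc1cc(O)c(C(C)=O)c(OCc2ccccc2)c1 | intermediate
17 | (E)-1-[2-(benzyloxy)-6-hydroxy-4-methoxyphenyl]-3-[4-({5,7-bis(benzyloxy)-2-[4-(benzyloxy)phenyl]-4-oxo-4H-chromen-6-yl}oxy)phenyl]prop-2-en-1-one | COc1cc(O)c(C(=O)/C=C/c2ccc(Oc3c(OCc4ccccc4)cc4oc(-c5ccc(OCc6ccccc6)cc5)cc(=O)c4c3OCc3ccccc3)cc2)c(OCc2ccccc2)c1 | intermediate
18 | 5-(benzyloxy)-2-[4-({5,7-bis(benzyloxy)-2-[4-(benzyloxy)phenyl]-4-oxo-4H-chromen-6-yl}oxy)phenyl]-7-methoxy-4H-chromen-4-one | COc1cc(OCc2ccccc2)c2c(=O)cc(-c3ccc(Oc4c(OCc5ccccc5)cc5oc(-c6ccc(OCc7ccccc7)cc6)cc(=O)c5c4OCc4ccccc4)cc3)oc2c1 | intermediate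
19 | neocryptomerin | COc1cc(O)c2c(=O)cc(-c3ccc(Oc4c(O)cc5oc(-c6ccc(O)cc6)cc(=O)c5c4O)cc3)oc2c1 | target

**Count**

Total steps: 10. Longest linear sequence: 7 steps (steps 1, 2, 5, 6, 8, 9, 10 from 1; equally steps 3, 4, 5, 6, 8, 9, 10 from 7).

**Steps most likely to fail**

1. Step 5. The lithiated pyranone may exchange a proton with the amide or add to a second pyranone instead of being acylated, or the sequence may stop at the open-chain ketone or at the fused lactone without aromatising. The fallback uses known chemistry, sets out from 7 and returns at 14. Commercial apigenin F1 would be benzylated at O7 and O4' (BnBr, K2CO3, acetone, reflux) to 7-(benzyloxy)-2-[4-(benzyloxy)phenyl]-5-hydroxy-4H-chromen-4-one F2. Iodination ortho to the free chelated hydroxyl (benzyltrimethylammonium dichloroiodate, CaCO3, CH2Cl2–MeOH, rt) should give 7-(benzyloxy)-2-[4-(benzyloxy)phenyl]-5-hydroxy-6-iodo-4H-chromen-4-one F3. Benzylation at O5 (BnBr, K2CO3, DMF, 70 °C) would give 5,7-bis(benzyloxy)-2-[4-(benzyloxy)phenyl]-6-iodo-4H-chromen-4-one F4. An Ullmann diaryl ether coupling of F4 with 7 (CuI, picolinic acid, K3PO4, DMSO, 100 °C) should then give 14, and the route continues at step 8.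

2. Step 2. Chloride or pyridine may add in conjugate fashion to the ynoyl chloride, or the enolate may be O-acylated, so that the acylating agent is consumed before the C-acyl ynone can cyclise. The fallback sets out from 3 and returns at 6. Commercial (E)-3-[4-(benzyloxy)phenyl]prop-2-enoic acid F5 would be converted by (COCl)2 and DMF (cat.) into the robust (E)-3-[4-(benzyloxy)phenyl]prop-2-enoyl chloride F6. This would C-acylate the magnesium enolate of 3 (MgCl2, pyridine, CH2Cl2) to give methyl (E)-2-acetyl-5-[4-(benzyloxy)phenyl]-3-oxopent-4-enoate F7. Heating with I2 (cat.) in DMSO at 120 °C should close the enol oxygen onto the enone to racemic methyl 6-[4-(benzyloxy)phenyl]-2-methyl-4-oxo-5,6-dihydro-4H-pyran-3-carboxylate F8 and dehydrogenate it in the same flask to 6. This is the oxidative cyclisation of step 9 applied to a cinnamoyl β-dicarbonyl compound.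

3. Step 8. Hydroxide may open the pyranone ring of unit 2 (retro-Claisen degradation) during the slow condensation of the doubly ortho-substituted acetophenone. The fallback sets out from 14 and returns at 18, bypassing 17 and step 9 by a Baker–Venkataraman sequence under non-hydroxide conditions. Pinnick oxidation (NaClO2, NaH2PO4, 2-methyl-2-butene, t-BuOH–THF–H2O) would give 4-({5,7-bis(benzyloxy)-2-[4-(benzyloxy)phenyl]-4-oxo-4H-chromen-6-yl}oxy)benzoic acid F9. Esterification with the phenol of 16 (EDC·HCl, DMAP, CH2Cl2) would give 2-acetyl-3-(benzyloxy)-5-methoxyphenyl 4-({5,7-bis(benzyloxy)-2-[4-(benzyloxy)phenyl]-4-oxo-4H-chromen-6-yl}oxy)benzoate F10. Acyl migration with LiN(SiMe3)2 (THF, −78 °C to rt) should give 1-[2-(benzyloxy)-6-hydroxy-4-methoxyphenyl]-3-[4-({5,7-bis(benzyloxy)-2-[4-(benzyloxy)phenyl]-4-oxo-4H-chromen-6-yl}oxy)phenyl]propane-1,3-dione F11. Cyclodehydration (p-TsOH cat., toluene, 90 °C) would then give 18.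

Further compounds
F1 | step 5 | apigenin (commercial partner of the fallback) | O=c1cc(-c2ccc(O)cc2)oc2cc(O)cc(O)c12
F2 | step 5 | 7-(benzyloxy)-2-[4-(benzyloxy)phenyl]-5-hydroxy-4H-chromen-4-one | O=c1cc(-c2ccc(OCc3ccccc3)cc2)oc2cc(OCc3ccccc3)cc(O)c12
F3 | step 5 | 7-(benzyloxy)-2-[4-(benzyloxy)phenyl]-5-hydroxy-6-iodo-4H-chromen-4-one | O=c1cc(-c2ccc(OCc3ccccc3)cc2)oc2cc(OCc3ccccc3)c(I)c(O)c12
F4 | step 5 | 5,7-bis(benzyloxy)-2-[4-(benzyloxy)phenyl]-6-iodo-4H-chromen-4-one | O=c1cc(-c2ccc(OCc3ccccc3)cc2)oc2cc(OCc3ccccc3)c(I)c(OCc3ccccc3)c12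
F5 | step 2 | (E)-3-[4-(benzyloxy)phenyl]prop-2-enoic acid | OC(=O)/C=C/c1ccc(OCc2ccccc2)cc1
F6 | step 2 | (E)-3-[4-(benzyloxy)phenyl]prop-2-enoyl chloride | ClC(=O)/C=C/c1ccc(OCc2ccccc2)cc1
F7 | step 2 | methyl (E)-2-acetyl-5-[4-(benzyloxy)phenyl]-3-oxopent-4-enoate | COC(=O)C(C(C)=O)C(=O)/C=C/c1ccc(OCc2ccccc2)cc1
F8 | step 2 | methyl 6-[4-(benzyloxy)phenyl]-2-methyl-4-oxo-5,6-dihydro-4H-pyran-3-carboxylate (racemic) | COC(=O)C1=C(C)OC(CC1=O)c1ccc(OCc2ccccc2)cc1
F9 | step 8 | 4-({5,7-bis(benzyloxy)-2-[4-(benzyloxy)phenyl]-4-oxo-4H-chromen-6-yl}oxy)benzoic acid | OC(=O)c1ccc(Oc2c(OCc3ccccc3)cc3oc(-c4ccc(OCc5ccccc5)cc4)cc(=O)c3c2OCc2ccccc2)cc1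
F10 | step 8 | 2-acetyl-3-(benzyloxy)-5-methoxyphenyl 4-({5,7-bis(benzyloxy)-2-[4-(benzyloxy)phenyl]-4-oxo-4H-chromen-6-yl}oxy)benzoate | CC(=O)c1c(OCc2ccccc2)cc(OC)cc1OC(=O)c1ccc(Oc2c(OCc3ccccc3)cc3oc(-c4ccc(OCc5ccccc5)cc4)cc(=O)c3c2OCc2ccccc2)cc1
F11 | step 8 | 1-[2-(benzyloxy)-6-hydroxy-4-methoxyphenyl]-3-[4-({5,7-bis(benzyloxy)-2-[4-(benzyloxy)phenyl]-4-oxo-4H-chromen-6-yl}oxy)phenyl]propane-1,3-dione | COc1cc(O)c(C(=O)CC(=O)c2ccc(Oc3c(OCc4ccccc4)cc4oc(-c5ccc(OCc6ccccc6)cc5)cc(=O)c4c3OCc3ccccc3)cc2)c(OCc2ccccc2)c1
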